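**Retrosynthetic overview**

- The target comes from global desilylation after a reductive SN2′ opening of an oxygen-bridged (4+3) cycloadduct; the opening gives the C22=C23 alkene and the C20 carbinol.
- Key step: an intramolecular (4+3) cycloaddition of a furan with an oxyallyl cation (an α-keto carbocation made from an α-chloro ketone) forms C17–C23 and C19–C20, closing the cyclopentane and the seven-membered ring together.
- The cycloaddition precursor comes from a Johnson–Claisen rearrangement (C14–C15 bond, C14 set by 1,3-chirality transfer, C10=C11 alkene) of the furfurylidene carbinol made from the diquinane ketone and furfural.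
- The side chain is attached by Felkin–Anh addition of an alkenyl organometallic (from (R)-but-3-yn-2-ol) to an acetyl diquinane; the acetyl diquinane comes from ozonolysis/aldol ring contraction of a cis-hydrindenone.
- Ring order: cyclopentanone ring (bought) → six-membered ring by Diels–Alder (isoprene + 3-methylcyclopent-2-enone), contracted to the second diquinane ring → cyclopentane and cycloheptenone by the (4+3) → bridge opening.

Assumption: locants used below are C1–C5 for the side chain (C1 = terminal CH3, C2 = CHOH, C3=C4, C5 = C(OH)CH3), C6–C13 for the diquinane (C6 bears the side chain, C9 = ring-fusion CH, C10=C11, C13 = ring-fusion C–CH3) and C14–C23 for the hydroazulenone (C14 on C11, C17 = ring-fusion CH, C18 = C=O, C20 = CHOH, C22=C23); where a name gives no descriptor, the SMILES defines the configuration.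

**Route**

Step 1
Reactants: 1 isoprene (2-methylbuta-1,3-diene); 2 3-methylcyclopent-2-en-1-one
Product: 3 (3aS,7aR)-3a,5-dimethyl-2,3,3a,4,7,7a-hexahydro-1H-inden-1-one (cis-fused)
Conditions: (R)-3,3-diphenyl-1-(2-methylphenyl)tetrahydro-1H,3H-pyrrolo[1,2-c][1,3,2]oxazaborole (20 mol %), AlBr3 (16 mol %), CH2Cl2, −40 to −20 °C
Reagents that add atoms: none
Why: Proposed new method: a catalytic enantioselective Diels–Alder reaction in which the AlBr3-activated oxazaborolidine binds the enone carbonyl and blocks one face, so that suprafacial addition of isoprene gives the cis ring fusion (quaternary C13–CH3 and C9–H) in the absolute sense shown, assigned by analogy and not verified for this dienophile, while the para rule puts the diene methyl on C5; the closest known reactions are the AlCl3-catalysed racemic cycloaddition of this same pair and oxazaborolidinium-catalysed asymmetric Diels–Alder reactions of cyclopent-2-enone.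

Step 2
Reactants: 3 (3aS,7aR)-3a,5-dimethyl-2,3,3a,4,7,7a-hexahydro-1H-inden-1-one
Product: 4 ethylene ketal of 3
Conditions: HOCH2CH2OH, p-TsOH (cat.), benzene, reflux, Dean–Stark
Reagents that add atoms: ethylene glycol, OCCO
Why: Acid-catalysed ketalisation masks the C10 ketone for the ozonolysis, aldol and organometallic steps and leaves the cis ring fusion (also the thermodynamic one) untouched.

Step 3
Reactants: 4 ethylene ketal of 3
Product: 6 ketal-protected acetylcyclopentene (cis-fused diquinene with acetyl on C6), via keto aldehyde 5 (not isolated)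
Conditions: O3, CH2Cl2/MeOH, −78 °C; Me2S; then KOH, MeOH/H2O, 25 °C
Reagents that add atoms: ozone, O=[O+][O-]
Why: Ozonolysis of the trisubstituted alkene gives the keto aldehyde, and intramolecular aldol condensation of the methyl ketone enolate (C6) onto the aldehyde (C7) contracts the six-membered ring to the acetylcyclopentene without touching a stereocentre.

Step 4
Reactants: 6 ketal-protected acetylcyclopentene
Product: 7 ketal-protected cis-4-acetyl-3a-methylhexahydropentalen-1(2H)-one (acetyl trans to the angular methyl)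
Conditions: H2 (1 atm), Pd/C (10 wt %), EtOAc, 25 °C
Reagents that add atoms: none
Why: Heterogeneous hydrogenation adds H2 from the convex face of the cis-fused bicycle (the face of CH3-13 and H-9), so H-6 ends up cis to the angular methyl and the acetyl group on the concave face; the same C6 epimer is expected to be favoured on equilibration of this α-epimerisable ketone.

Step 5
Reactants: 8 (R)-but-3-yn-2-ol
Product: 9 (R)-tert-butyl(but-3-yn-2-yloxy)dimethylsilane
Conditions: t-BuMe2SiCl, imidazole, DMF, 25 °C
Reagents that add atoms: tert-butyldimethylsilyl chloride, CC(C)(C)[Si](C)(C)Cl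
Why: Standard silylation protects the propargylic alcohol, whose (R) centre becomes C2 of the target.

Step 6
Reactants: 9 (R)-tert-butyl(but-3-yn-2-yloxy)dimethylsilane
Product: 11 (R,E)-tert-butyl[(4-iodobut-3-en-2-yl)oxy]dimethylsilane, via alkenylzirconocene 10 (not isolated)
Conditions: Cp2Zr(H)Cl, THF, 25 °C; then I2, 0 °C
Reagents that add atoms: iodine, II
Why: Hydrozirconation adds Zr–H syn with zirconium on the terminal carbon, and iodinolysis with retention gives the (E)-alkenyl iodide.

Step 7
Reactants: 7 ketal-protected acetyl diquinane; 11 (R,E)-alkenyl iodide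
Product: 13 tertiary alcohol with the (2S,3E,5R)-5-(tert-butyldimethylsilyloxy)-2-hydroxyhex-3-en-2-yl side chain on C6, via alkenyllithium 12 (not isolated)
Conditions: 11, t-BuLi (2 equiv), Et2O, −78 °C; CeCl3, THF, −78 °C; then 7; aq NH4Cl
Reagents that add atoms: none
Why: Iodine–lithium exchange keeps the E geometry, and 1,2-addition of the derived organocerium reagent to the methyl ketone under Felkin–Anh control (quaternary C13 anti to the incoming nucleophile) sets the tertiary carbinol C5 as (S).

Step 8
Reactants: 13 tertiary alcohol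
Product: 14 triethylsilyl ether of 13
Conditions: Et3SiOTf, 2,6-lutidine, CH2Cl2, −78 to 0 °C
Reagents that add atoms: triethylsilyl trifluoromethanesulfonate, CC[Si](CC)(CC)OS(=O)(=O)C(F)(F)F
Why: Silyl triflate silylation protects the acid-sensitive tertiary allylic alcohol before the Claisen and Lewis-acid steps.

Step 9
Reactants: 14 triethylsilyl ether
Product: 15 diquinane ketone (cis-3a-methylhexahydropentalen-1(2H)-one bearing the bis-silylated side chain on C6, trans to CH3)
Conditions: pyridinium p-toluenesulfonate (cat.), acetone/H2O (10:1), 40 °C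
Reagents that add atoms: water, O
Why: Mild acid-catalysed hydrolysis of the dioxolane frees the C10 ketone while the hindered tertiary triethylsilyl and secondary tert-butyldimethylsilyl ethers survive.

Step 10
Reactants: 15 diquinane ketone; 16 furfural (furan-2-carbaldehyde)
Product: 17 (E)-furfurylidene enone (C10 ketone, exocyclic C11=C14 alkene)
Conditions: NaOH (aq), EtOH, 25 °C
Reagents that add atoms: none
Why: Claisen–Schmidt aldol condensation occurs at the only enolisable methylene next to the ketone (C11) and gives the E alkene with the furyl group anti to the carbonyl.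

Step 11
Reactants: 17 (E)-furfurylidene enone
Product: 18 allylic alcohol (C10–OH on the concave face)
Conditions: NaBH4, CeCl3·7H2O, MeOH, −40 °C
Reagents that add atoms: none
Why: Luche 1,2-reduction delivers hydride to C10 from the convex face of the cis-fused diquinane, placing the hydroxyl on the concave face.

Step 12
Reactants: 18 allylic alcohol
Product: 21 ethyl (3R)-3-(furan-2-yl)-3-(diquinenyl)propanoate (C14 R and C10=C11 alkene), via mixed orthoester 19 (not isolated), via ketene acetal 20 (not isolated)
Conditions: CH3C(OEt)3, EtCO2H (cat.), xylene, 135 °C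
Reagents that add atoms: triethyl orthoacetate, CC(OCC)(OCC)OCC
Why: In the Johnson–Claisen rearrangement the suprafacial [3,3] shift forms C14–C15 on the face from which the C10 oxygen leaves, so the C10 configuration and the E geometry fix C14 as (R) and the double bond moves to C10=C11.

Step 13
Reactants: 21 ethyl ester
Product: 23 (E)-enone (C16=C17 conjugated to the C18 methyl ketone), via aldehyde 22 (not isolated)
Conditions: i-Bu2AlH (1.1 equiv), CH2Cl2, −78 °C; MeOH; then Ph3P=CHC(O)CH3, −78 to 25 °C
Reagents that add atoms: 1-(triphenylphosphoranylidene)propan-2-one, CC(=O)C=P(c1ccccc1)(c1ccccc1)c1ccccc1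
Why: Half-reduction of the ester to the aldehyde followed by in situ Wittig olefination with the stabilised ylide gives the E enone and adds C17–C19.

Step 14
Reactants: 23 (E)-enone
Product: 25 α-chloro ketone (chlorine on C17; mixture of C17 epimers), via silyl enol ether 24 (not isolated)
Conditions: [(Ph3P)CuH]6 (5 mol %), PhMe2SiH, toluene, 25 °C; then N-chlorosuccinimide, THF, 0 °C
Reagents that add atoms: N-chlorosuccinimide, O=C1CCC(=O)N1Cl
Why: Copper hydride-catalysed conjugate hydrosilylation gives the C17=C18 silyl enol ether regiospecifically, and electrophilic chlorination puts chlorine on C17; that centre is planarised in the next step, so its configuration does not matter.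

Step 15
Reactants: 25 α-chloro ketone
Product: 27 oxygen-bridged cycloadduct (8-oxabicyclo[3.2.1]oct-6-en-3-one fused to the new cyclopentane; H-14, H-17 and the oxygen bridge on one face), via oxyallyl cation 26 (not isolated)
Conditions: Et3N, CF3CH2OH, 0 to 25 °C
Reagents that add atoms: none
Why: Dehydrochlorination in the ionising solvent gives the oxyallyl cation, an α-keto carbocation whose normally nucleophilic α-carbons C17 and C19 bond to the normally nucleophilic furan carbons C23 and C20 in an intramolecular (4+3) cycloaddition (Föhlisch conditions); the three-carbon tether is expected to favour a compact transition state of the Z cation with the bulky C14 alkenyl group turned away from the cation, which sets C17, C20 and C23 with H-14, H-17 and the bridge oxygen cis.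

Step 16
Reactants: 27 oxygen-bridged cycloadduct
Product: 28 ring-opened ketone (C22=C23 alkene, C20 triethylsilyl ether, side chain still bis-silylated)
Conditions: Et3SiH (3 equiv), Et3SiOTf (10 mol %), 2,6-di-tert-butyl-4-methylpyridine (20 mol %), CH2Cl2, −78 °C
Reagents that add atoms: triethylsilane, CC[SiH](CC)CC
Why: Proposed new method: silyl triflate-catalysed ionic hydrogenation in which the silylated bridging oxonium ionises at the strained tertiary allylic C23–O bond, Et3SiH delivers hydride to the less hindered allyl terminus C21 (net SN2′ result: C21H2 and C22=C23) and the released silylium carries the chain so that O20 emerges as its triethylsilyl ether with C17 and C20 untouched; the closest known reactions are Et3SiH/Lewis acid reductive cleavage of allylic and tertiary ethers and the hydride-induced SN2′ ring opening of 8-oxabicyclo[3.2.1]oct-6-enes by hydroalumination–elimination.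

Step 17
Reactants: 28 ring-opened tris-silyl ketone
Product: 29 target compound
Conditions: HF·pyridine, pyridine, THF, 0 to 25 °C
Reagents that add atoms: none
Why: Buffered fluoride-mediated desilylation removes the three silyl ethers under non-basic conditions that leave the β-hydroxy ketone and the epimerisable, β,γ-unsaturated C17 centre intact.

**Compound list**

1 | isoprene | C=CC(C)=C | starting material
2 | 3-methylcyclopent-2-en-1-one | CC1=CC(=O)CC1 | starting material
3 | (3aS,7aR)-3a,5-dimethyl-2,3,3a,4,7,7a-hexahydro-1H-inden-1-one | CC1=CC[C@H]2C(=O)CC[C@@]2(C)C1 | intermediate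
4 | ethylene ketal of 3 | CC1=CC[C@H]2C3(OCCO3)CC[C@@]2(C)C1 | intermediate
5 | 2-[(6R,7S)-7-methyl-7-(2-oxopropyl)-1,4-dioxaspiro[4.4]nonan-6-yl]acetaldehyde | CC(=O)C[C@]1(C)CCC2(OCCO2)[C@@H]1CC=O | intermediate (not isolated)
6 | ketal-protected cis-fused 4-acetyl-3a-methyl-tetrahydropentalen-1-one (C6=C7 alkene) | CC(=O)C1=CC[C@H]2C3(OCCO3)CC[C@]21C | intermediate
7 | ketal-protected cis-4-acetyl-3a-methylhexahydropentalen-1(2H)-one, acetyl trans to CH3 | CC(=O)[C@H]1CC[C@H]2C3(OCCO3)CC[C@]21C | intermediate
8 | (R)-but-3-yn-2-ol | C[C@@H](O)C#C | starting material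
9 | (R)-tert-butyl(but-3-yn-2-yloxy)dimethylsilane | C[C@@H](O[Si](C)(C)C(C)(C)C)C#C | intermediate
10 | (E)-alkenyl(chloro)zirconocene from 9 | C[C@@H](O[Si](C)(C)C(C)(C)C)/C=C/[Zr](Cl)(C1C=CC=C1)C1C=CC=C1 | intermediate (not isolated)
11 | (R,E)-tert-butyl[(4-iodobut-3-en-2-yl)oxy]dimethylsilane | C[C@@H](O[Si](C)(C)C(C)(C)C)/C=C/I | intermediate
12 | (R,E)-alkenyllithium from 11 | C[C@@H](O[Si](C)(C)C(C)(C)C)/C=C/[Li] | intermediate (not isolated)
13 | ketal-protected diquinane with the (2S,3E,5R)-5-(TBSO)-2-hydroxyhex-3-en-2-yl side chain | C[C@@H](O[Si](C)(C)C(C)(C)C)/C=C/[C@](C)(O)[C@H]1CC[C@H]2C3(OCCO3)CC[C@]21C | intermediate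
14 | triethylsilyl ether of 13 | C[C@@H](O[Si](C)(C)C(C)(C)C)/C=C/[C@](C)(O[Si](CC)(CC)CC)[C@H]1CC[C@H]2C3(OCCO3)CC[C@]21C | intermediate
15 | diquinane ketone (C10 ketone, bis-silylated side chain) | C[C@@H](O[Si](C)(C)C(C)(C)C)/C=C/[C@](C)(O[Si](CC)(CC)CC)[C@H]1CC[C@H]2C(=O)CC[C@]21C | intermediate
16 | furfural | O=Cc1ccco1 | starting material
17 | (E)-furfurylidene enone | C[C@@H](O[Si](C)(C)C(C)(C)C)/C=C/[C@](C)(O[Si](CC)(CC)CC)[C@H]1CC[C@H]2C(=O)/C(=C/c3ccco3)C[C@]21C | intermediate
18 | allylic alcohol (C10–OH on the concave face) | C[C@@H](O[Si](C)(C)C(C)(C)C)/C=C/[C@](C)(O[Si](CC)(CC)CC)[C@H]1CC[C@H]2[C@@H](O)/C(=C/c3ccco3)C[C@]21C | intermediate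
19 | mixed orthoester of 18 | C[C@@H](O[Si](C)(C)C(C)(C)C)/C=C/[C@](C)(O[Si](CC)(CC)CC)[C@H]1CC[C@H]2[C@@H](OC(C)(OCC)OCC)/C(=C/c3ccco3)C[C@]21C | intermediate (not isolated)
20 | allyl ketene acetal | C[C@@H](O[Si](C)(C)C(C)(C)C)/C=C/[C@](C)(O[Si](CC)(CC)CC)[C@H]1CC[C@H]2[C@@H](OC(=C)OCC)/C(=C/c3ccco3)C[C@]21C | intermediate (not isolated)
21 | ethyl ester, C14 (R), C10=C11 | C[C@@H](O[Si](C)(C)C(C)(C)C)/C=C/[C@](C)(O[Si](CC)(CC)CC)[C@H]1CC[C@H]2C=C([C@@H](CC(=O)OCC)c3ccco3)C[C@]21C | intermediate
22 | aldehyde (C16) | C[C@@H](O[Si](C)(C)C(C)(C)C)/C=C/[C@](C)(O[Si](CC)(CC)CC)[C@H]1CC[C@H]2C=C([C@@H](CC=O)c3ccco3)C[C@]21C | intermediate (not isolated)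
23 | (E)-enone | C[C@@H](O[Si](C)(C)C(C)(C)C)/C=C/[C@](C)(O[Si](CC)(CC)CC)[C@H]1CC[C@H]2C=C([C@@H](C/C=C/C(C)=O)c3ccco3)C[C@]21C | intermediate
24 | (Z)-dimethylphenylsilyl enol ether | C[C@@H](O[Si](C)(C)C(C)(C)C)/C=C/[C@](C)(O[Si](CC)(CC)CC)[C@H]1CC[C@H]2C=C([C@@H](CC/C=C(\O[Si](C)(C)c4ccccc4)C)c3ccco3)C[C@]21C | intermediate (not isolated)
25 | α-chloro ketone (C17 epimers) | C[C@@H](O[Si](C)(C)C(C)(C)C)/C=C/[C@](C)(O[Si](CC)(CC)CC)[C@H]1CC[C@H]2C=C([C@@H](CCC(Cl)C(C)=O)c3ccco3)C[C@]21C | intermediate
26 | oxyallyl cation (zwitterion form) | C[C@@H](O[Si](C)(C)C(C)(C)C)/C=C/[C@](C)(O[Si](CC)(CC)CC)[C@H]1CC[C@H]2C=C([C@@H](CC[CH+]C([O-])=C)c3ccco3)C[C@]21C | intermediate (not isolated)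
27 | oxygen-bridged (4+3) cycloadduct | C[C@@H](O[Si](C)(C)C(C)(C)C)/C=C/[C@](C)(O[Si](CC)(CC)CC)[C@H]1CC[C@H]2C=C([C@H]3CC[C@H]4C(=O)C[C@H]5C=C[C@@]34O5)C[C@]21C | intermediate
28 | ring-opened tris-silyl ketone | C[C@@H](O[Si](C)(C)C(C)(C)C)/C=C/[C@](C)(O[Si](CC)(CC)CC)[C@H]1CC[C@H]2C=C([C@H]3CC[C@H]4C(=O)C[C@H](O[Si](CC)(CC)CC)CC=C34)C[C@]21C | intermediate
29 | CNP0358460.1 | C[C@@H](O)/C=C/[C@](C)(O)[C@H]1CC[C@H]2C=C([C@H]3CC[C@H]4C(=O)C[C@H](O)CC=C34)C[C@]21C | target

**Step count and risks**

Total step count: 17. Longest linear sequence: 15 (steps 1–4 and 7–17); steps 5 and 6 make the side-chain iodide.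

The three steps most likely to fail are steps 1, 15 and 16.

Step 1 (asymmetric Diels–Alder). A β,β-disubstituted cyclopentenone is a sluggish dienophile, and both the level and the sense of induction are unproven. The fallback does not use 1 and 2. It sets out from commercial 5-methyl-2,3-dihydro-1H-inden-1-one F1 and comes back to the route at 3. Reduction with BH3·SMe2 and (S)-1-methyl-3,3-diphenyltetrahydro-1H,3H-pyrrolo[1,2-c][1,3,2]oxazaborole gives (R)-5-methyl-2,3-dihydro-1H-inden-1-ol F2. Birch reduction of its lithium alkoxide (Li, NH3, t-BuOH) gives (R)-5-methyl-2,3,4,7-tetrahydro-1H-inden-1-ol F3. Hydroxyl-directed Simmons–Smith cyclopropanation (Et2Zn, CH2I2) of the tetrasubstituted allylic alkene, syn to the hydroxyl, gives the cyclopropyl carbinol F4. Dess–Martin oxidation gives the cyclopropyl ketone F5. Li in NH3 then cleaves the exocyclic cyclopropane bond that overlaps with the carbonyl, which unveils the angular methyl on the face chosen by the carbinol; protonation of the enolate gives the cis-fused ketone 3.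

Step 15 ((4+3) cycloaddition). The cation can be diverted (solvolysis, Favorskii, furan alkylation) or can add through the extended instead of the compact transition state. Both modes give H-14 and H-17 cis, so only C20 would be wrong. The fallback sets out from 25 and comes back at 29. The extended mode gives the bridge-epimeric cycloadduct F6. Et3SiH with BF3·OEt2 in CH2Cl2 at −78 °C opens it to the free 20-epi alcohol F7. Mitsunobu inversion (4-nitrobenzoic acid, PPh3, diisopropyl azodicarboxylate) gives the 4-nitrobenzoate F8 with the natural C20 configuration. K2CO3 in MeOH releases the bis-silyl alcohol F9, and HF·pyridine gives 29.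

Step 16 (ionic SN2′ opening). The Lewis acid may instead ionise the tertiary allylic silyl ether, reduce the ketone or cause elimination toward C17. The fallback sets out from 27 and comes back at 28. i-Bu2AlH (excess) in refluxing hexane reduces the ketone and opens the bridge by hydride delivery to C21, giving the diol F10 (C18 carbinol as an epimer mixture). Et3SiCl and imidazole at −20 °C silylate the less hindered C20 hydroxyl to give the mono-silyl ether F11. Dess–Martin oxidation of the C18 carbinol then gives 28.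

**Further compounds**

F1 | step 1 | 5-methyl-2,3-dihydro-1H-inden-1-one | Cc1ccc2c(c1)CCC2=O
F2 | step 1 | (R)-5-methyl-2,3-dihydro-1H-inden-1-ol | Cc1ccc2c(c1)CC[C@H]2O
F3 | step 1 | (R)-5-methyl-2,3,4,7-tetrahydro-1H-inden-1-ol | CC1=CCC2=C(C1)CC[C@H]2O
F4 | step 1 | cyclopropyl carbinol (CH2 bridge across C3a–C7a, syn to OH) | CC1=CC[C@]23C[C@@]2(C1)CC[C@H]3O
F5 | step 1 | cyclopropyl ketone from F4 | CC1=CC[C@]23C[C@@]2(C1)CCC3=O
F6 | step 15 | bridge-epimeric cycloadduct (oxygen bridge anti to H-14 and H-17) | C[C@@H](O[Si](C)(C)C(C)(C)C)/C=C/[C@](C)(O[Si](CC)(CC)CC)[C@H]1CC[C@H]2C=C([C@H]3CC[C@H]4C(=O)C[C@@H]5C=C[C@]34O5)C[C@]21C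
F7 | step 15 | 20-epi alcohol (side chain bis-silylated) | C[C@@H](O[Si](C)(C)C(C)(C)C)/C=C/[C@](C)(O[Si](CC)(CC)CC)[C@H]1CC[C@H]2C=C([C@H]3CC[C@H]4C(=O)C[C@@H](O)CC=C34)C[C@]21C
F8 | step 15 | C20 4-nitrobenzoate with natural configuration | C[C@@H](O[Si](C)(C)C(C)(C)C)/C=C/[C@](C)(O[Si](CC)(CC)CC)[C@H]1CC[C@H]2C=C([C@H]3CC[C@H]4C(=O)C[C@H](OC(=O)c5ccc(cc5)[N+](=O)[O-])CC=C34)C[C@]21C
F9 | step 15 | bis-silyl alcohol (free C20–OH) | C[C@@H](O[Si](C)(C)C(C)(C)C)/C=C/[C@](C)(O[Si](CC)(CC)CC)[C@H]1CC[C@H]2C=C([C@H]3CC[C@H]4C(=O)C[C@H](O)CC=C34)C[C@]21C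
F10 | step 16 | C18,C20-diol (C18 epimers) | C[C@@H](O[Si](C)(C)C(C)(C)C)/C=C/[C@](C)(O[Si](CC)(CC)CC)[C@H]1CC[C@H]2C=C([C@H]3CC[C@H]4C(O)C[C@H](O)CC=C34)C[C@]21C
F11 | step 16 | C20 triethylsilyl ether with free C18 carbinol | C[C@@H](O[Si](C)(C)C(C)(C)C)/C=C/[C@](C)(O[Si](CC)(CC)CC)[C@H]1CC[C@H]2C=C([C@H]3CC[C@H]4C(O)C[C@H](O[Si](CC)(CC)CC)CC=C34)C[C@]21C
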